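**Retrosynthetic overview** (flavone numbering for target atoms)

1. Feature: in ring A, C6 is a bare CH between the oxygen-bearing carbons C5 and C7, so ring A is cut at C5–C6 and C6–C7 into one nucleophilic carbon (the α-carbon of tert-butyl acetate) and two ester carbonyls held on a finished ring C.
2. That precursor is pyranone diester 7: ring C with ring B at C2, the future C5 as the methyl ester on pyranone C3, and the future C8–C7 as the acetate arm on pyranone C2.
3. 7 is cut at C4–C4a and O1–C2 into dimethyl 3-oxoglutarate (C5, C4a, C8a, C8, C7) and 3-(4-benzyloxyphenyl)propioloyl chloride (C4, C3, C2, ring B).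
4. After the annulation the extra C6 carboxyl is removed, O7 is sulfated while O5–H is hydrogen-bonded to the C4 carbonyl, and O4′ is debenzylated last.
5. Ring order: ring B is bought, ring C is closed in step 3, ring A in step 4.

Key step: step 4

Assumption: the target is drawn as the free hydrogen sulfate; because aryl hydrogen sulfates are strong acids that hydrolyse on storage, the sulfate is carried as its sodium salt and the acid form is set free only in the last operation and kept cold. The target has no stereocentre.

**Route**

Step 1
Reactants: 1 1-benzyloxy-4-ethynylbenzene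
Product: 3 3-(4-benzyloxyphenyl)prop-2-ynoic acid, via lithium acetylide 2 (not isolated)
Conditions: n-BuLi (1.05 equiv), THF, −78 °C; CO2 (gas), −78 °C → rt; 1 M HCl
Reagents that add atoms: carbon dioxide, O=C=O
Why: Deprotonation of a terminal alkyne and carboxylation of the lithium acetylide is the standard entry to arylpropiolic acids, and the benzyl ether is inert to n-BuLi at −78 °C.

Step 2
Reactants: 3 3-(4-benzyloxyphenyl)prop-2-ynoic acid
Product: 4 3-(4-benzyloxyphenyl)prop-2-ynoyl chloride
Conditions: (COCl)2 (1.3 equiv), DMF (cat.), CH2Cl2, 0 °C → rt; evaporate; used crude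
Reagents that add atoms: oxalyl chloride, O=C(Cl)C(=O)Cl
Why: DMF-catalysed acid chloride formation with oxalyl chloride is mild enough for an arylpropiolic acid and gives only gaseous co-products, so the crude chloride can be used directly.

Step 3
Reactants: 4 3-(4-benzyloxyphenyl)prop-2-ynoyl chloride; 5 dimethyl 3-oxoglutarate
Product: 7 methyl 6-(4-benzyloxyphenyl)-2-(2-methoxy-2-oxoethyl)-4-oxo-4H-pyran-3-carboxylate, via C-acylated ynone 6 (not isolated)
Conditions: 5 (1.3 equiv), MgCl2 (1.3 equiv), pyridine (2.6 equiv), CH2Cl2, 0 °C; 4 added, 0 °C → rt; 1 M HCl wash; then DMAP (0.1 equiv), CH2Cl2, rt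
Reagents that add atoms: none
Why: Soft enolisation of the β-keto ester as its magnesium chelate directs the acid chloride to carbon (C-acylation of a 1,3-dicarbonyl), and the enol oxygen of the resulting tricarbonyl then adds to the ynone in a 6-endo-dig oxa-Michael closure, the mode by which ortho-hydroxyaryl ynones give chromones; 5 is symmetric, so either methylene gives the same product, and its excess limits double acylation.

Step 4
Reactants: 7 methyl 6-(4-benzyloxyphenyl)-2-(2-methoxy-2-oxoethyl)-4-oxo-4H-pyran-3-carboxylate; 8 tert-butyl acetate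
Product: 11 tert-butyl 2-(4-benzyloxyphenyl)-5,7-dihydroxy-4-oxo-4H-chromene-6-carboxylate, via lithium enolate of tert-butyl acetate 9 (not isolated), via mono-Claisen keto ester 10 (not isolated)
Conditions: LiN(iPr)2 (4.0 equiv), 8 (4.2 equiv), THF, −78 °C; 7 added, −78 → 0 °C; AcOH (4.2 equiv), 0 °C; DBU (3 equiv), rt; 1 M HCl
Reagents that add atoms: none
Why: Proposed new method: the first equivalent of 9 removes a C8 proton of 7, and the extended enolate so formed, whose ring carbons are no longer open to conjugate attack, is acylated by further 9 at the pyranone C3 methyl ester, which lithium chelation to the C4 oxygen keeps electrophilic (Claisen condensation, C5–C6 bond), to give the dianion of 10. That dianion cannot close because its C7 ester is then an enolate, so acetic acid returns it to neutral 10 and DBU sets up the monoanion equilibrium in which the C6 enolate of the β-keto ester faces a C8-protonated C7 methyl ester and attacks it (Dieckmann condensation, C6–C7 bond). Ring A closes in a 6-exo-trig mode (6-enolendo-exo-trig in enolate terms), methoxide leaves, and enolisation of the cyclic triketone to the 5,7-dihydroxybenzoate is irreversible and pulls both equilibria forward. The closest known reaction type is the tandem Claisen and Dieckmann condensation of homophthalate diesters with acetate enolates to 1,3-dihydroxynaphthalene-2-carboxylates, together with the mild-base aromatisation of open polyketo esters; its transfer to a 4-pyranone diester is the untested part. No stereocentre is formed. The selectivities needed are ester acylation over conjugate addition and ring opening of the pyranone, secured by the early C8 deprotonation, and closure of C6 onto the C7 methyl ester in preference to closure of C8 onto the acetate carbonyl, secured by the bulk of the tert-butyl ester.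

Step 5
Reactants: 11 tert-butyl 2-(4-benzyloxyphenyl)-5,7-dihydroxy-4-oxo-4H-chromene-6-carboxylate
Product: 13 2-(4-benzyloxyphenyl)-5,7-dihydroxy-4H-chromen-4-one (4′-O-benzylapigenin), via chromone-6-carboxylic acid 12 (not isolated)
Conditions: TFA/CH2Cl2 (1:2), rt; evaporate (toluene chase); DMSO, 110 °C
Reagents that add atoms: none
Why: Acidolysis of the tert-butyl ester followed by thermal protodecarboxylation should be easy because the carboxyl sits between two hydroxyls and para to the ring oxygen (ipso-protonation, as for 2,4,6-trihydroxybenzoic acids), and a benzyl aryl ether tolerates TFA at room temperature.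

Step 6
Reactants: 13 2-(4-benzyloxyphenyl)-5,7-dihydroxy-4H-chromen-4-one
Product: 14 sodium 2-(4-benzyloxyphenyl)-5-hydroxy-4-oxo-4H-chromen-7-yl sulfate
Conditions: SO3·pyridine (3 equiv), pyridine, rt → 40 °C; aq. NaHCO3 to pH 8; C18 chromatography
Reagents that add atoms: sulfur trioxide pyridine complex, O=S(=O)([O-])[n+]1ccccc1; sodium hydrogen carbonate, [Na+].OC(=O)[O-]
Why: O-Sulfation of a phenol with an SO3–amine complex should take place only at the acidic 7-hydroxyl, because the 5-hydroxyl is locked in a hydrogen bond to the C4 carbonyl and is a poor nucleophile under these mild conditions.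

Step 7
Reactants: 14 sodium 2-(4-benzyloxyphenyl)-5-hydroxy-4-oxo-4H-chromen-7-yl sulfate
Product: 16 apigenin 7-sulfate (5-hydroxy-2-(4-hydroxyphenyl)-4-oxo-4H-chromen-7-yl hydrogen sulfate), via sodium apigenin 7-sulfate 15 (not isolated)
Conditions: H2 (1 atm), 10% Pd/C, MeOH/H2O, rt; filter; HCl (1.0 equiv), 0 °C; C18 desalting; lyophilise
Reagents that add atoms: none
Why: Catalytic hydrogenolysis of the benzyl aryl ether under neutral conditions should leave the aryl sulfate salt and the flavone C2–C3 double bond untouched, and one equivalent of acid in the cold then gives the hydrogen sulfate form.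

**Compound list**

1 | 1-benzyloxy-4-ethynylbenzene | C#Cc1ccc(OCc2ccccc2)cc1 | starting material
2 | lithium (4-benzyloxyphenyl)acetylide | [Li]C#Cc1ccc(OCc2ccccc2)cc1 | intermediate
3 | 3-(4-benzyloxyphenyl)prop-2-ynoic acid | OC(=O)C#Cc1ccc(OCc2ccccc2)cc1 | intermediate
4 | 3-(4-benzyloxyphenyl)prop-2-ynoyl chloride | ClC(=O)C#Cc1ccc(OCc2ccccc2)cc1 | intermediate
5 | dimethyl 3-oxoglutarate | COC(=O)CC(=O)CC(=O)OC | starting material
6 | dimethyl 2-[3-(4-benzyloxyphenyl)prop-2-ynoyl]-3-oxopentanedioate (drawn as the triketo tautomer; present as an enol, no defined configuration) | COC(=O)CC(=O)C(C(=O)C#Cc1ccc(OCc2ccccc2)cc1)C(=O)OC | intermediate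
7 | methyl 6-(4-benzyloxyphenyl)-2-(2-methoxy-2-oxoethyl)-4-oxo-4H-pyran-3-carboxylate | COC(=O)Cc1oc(-c2ccc(OCc3ccccc3)cc2)cc(=O)c1C(=O)OC | intermediate
8 | tert-butyl acetate | CC(=O)OC(C)(C)C | starting material
9 | lithium enolate of tert-butyl acetate | [Li]OC(=C)OC(C)(C)C | intermediate
10 | tert-butyl 3-[6-(4-benzyloxyphenyl)-2-(2-methoxy-2-oxoethyl)-4-oxo-4H-pyran-3-yl]-3-oxopropanoate | COC(=O)Cc1oc(-c2ccc(OCc3ccccc3)cc2)cc(=O)c1C(=O)CC(=O)OC(C)(C)C | intermediate
11 | tert-butyl 2-(4-benzyloxyphenyl)-5,7-dihydroxy-4-oxo-4H-chromene-6-carboxylate | CC(C)(C)OC(=O)c1c(O)cc2oc(-c3ccc(OCc4ccccc4)cc3)cc(=O)c2c1O | intermediate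
12 | 2-(4-benzyloxyphenyl)-5,7-dihydroxy-4-oxo-4H-chromene-6-carboxylic acid | OC(=O)c1c(O)cc2oc(-c3ccc(OCc4ccccc4)cc3)cc(=O)c2c1O | intermediate
13 | 2-(4-benzyloxyphenyl)-5,7-dihydroxy-4H-chromen-4-one (4′-O-benzylapigenin) | O=c1cc(-c2ccc(OCc3ccccc3)cc2)oc2cc(O)cc(O)c12 | intermediate
14 | sodium 2-(4-benzyloxyphenyl)-5-hydroxy-4-oxo-4H-chromen-7-yl sulfate | [Na+].O=c1cc(-c2ccc(OCc3ccccc3)cc2)oc2cc(OS(=O)(=O)[O-])cc(O)c12 | intermediate
15 | sodium 5-hydroxy-2-(4-hydroxyphenyl)-4-oxo-4H-chromen-7-yl sulfate (sodium apigenin 7-sulfate) | [Na+].O=c1cc(-c2ccc(O)cc2)oc2cc(OS(=O)(=O)[O-])cc(O)c12 | intermediate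
16 | apigenin 7-sulfate | O=c1cc(-c2ccc(O)cc2)oc2cc(OS(=O)(=O)O)cc(O)c12 | target

**Step count**

Total: 7 steps. Longest linear sequence: 7 steps (1 → 3 → 4 → 7 → 11 → 13 → 14 → 16); compounds 5 and 8 are bought.

**Steps most likely to fail**

1. Step 4 (key step). The C8-deprotonated extended enolate may be too electron-rich for the first acylation, so that 7 is returned. Alternatively, the acetate enolate may add in conjugate fashion to the pyranone and open it, or the sequence may stall at the open keto ester with retro-Claisen loss of the acetate unit. The fallback uses the established ynone route to flavones; it sets out from 1 and comes back at 13. Commercial 2,4,6-trihydroxybenzaldehyde would be protected with MOMCl and NaH in DMF to give 2,4,6-tris(methoxymethoxy)benzaldehyde F1. Acetylide 2, made from 1 as in step 1, would add to F1 in THF at −78 °C to give racemic 3-(4-benzyloxyphenyl)-1-[2,4,6-tris(methoxymethoxy)phenyl]prop-2-yn-1-ol F2. Oxidation with MnO2 in CH2Cl2 would give 3-(4-benzyloxyphenyl)-1-[2,4,6-tris(methoxymethoxy)phenyl]prop-2-yn-1-one F3. HCl in MeOH at 50 °C would remove the three acetals, and the freed ortho-hydroxyaryl ynone should close 6-endo-dig (completed with K2CO3 in acetone if needed) to 13, which continues with step 6.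

2. Step 3. The magnesium enolate or pyridine may add in conjugate fashion to the arylpropioloyl chloride and to the ynone product, giving oligomers in place of clean C-acylation. O-acylation, double acylation, or ring closure through the 5-exo-dig mode to a furanone are further risks. The fallback replaces the ynone by an enone and restores the oxidation level afterwards, as in the chalcone route to flavones; it sets out from 5 and comes back at 7. Commercial (E)-3-(4-benzyloxyphenyl)acrylic acid would be converted with (COCl)2 and catalytic DMF into (E)-3-(4-benzyloxyphenyl)prop-2-enoyl chloride F4, which is far less prone to conjugate addition. C-Acylation of 5 under the same MgCl2/pyridine conditions would give dimethyl 2-[(E)-3-(4-benzyloxyphenyl)prop-2-enoyl]-3-oxopentanedioate F5. TsOH in toluene at 80 °C should close the enol onto the enone (6-endo-trig oxa-Michael) to racemic methyl 6-(4-benzyloxyphenyl)-2-(2-methoxy-2-oxoethyl)-4-oxo-5,6-dihydro-4H-pyran-3-carboxylate F6. Dehydrogenation with DDQ in dioxane at reflux would then give 7.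

3. Step 7. Sulfur-containing residues from the sulfation may slow the palladium catalyst, so that debenzylation is incomplete. Long exposure may start to reduce the C2–C3 double bond, and the sulfate ester may hydrolyse once the free acid is concentrated. The fallback reverses the order of debenzylation and sulfation; it sets out from 13 and comes back at 15. Hydrogenolysis of 13 (H2, Pd/C, THF/MeOH) with no sulfur present would give apigenin F7. One equivalent of SO3·pyridine in pyridine at 0 °C, then NaHCO3, should sulfate mainly the most acidic 7-hydroxyl, since the 5-hydroxyl is hydrogen-bonded and the 4′-hydroxyl is less acidic. Reversed-phase chromatography would remove the 4′-sulfate and the disulfate and give 15, which is acidified as in step 7 immediately before use.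

**Further compounds**

F1 | step 4 | 2,4,6-tris(methoxymethoxy)benzaldehyde | COCOc1cc(OCOC)c(C=O)c(OCOC)c1
F2 | step 4 | racemic 3-(4-benzyloxyphenyl)-1-[2,4,6-tris(methoxymethoxy)phenyl]prop-2-yn-1-ol | COCOc1cc(OCOC)c(C(O)C#Cc2ccc(OCc3ccccc3)cc2)c(OCOC)c1
F3 | step 4 | 3-(4-benzyloxyphenyl)-1-[2,4,6-tris(methoxymethoxy)phenyl]prop-2-yn-1-one | COCOc1cc(OCOC)c(C(=O)C#Cc2ccc(OCc3ccccc3)cc2)c(OCOC)c1
F4 | step 3 | (E)-3-(4-benzyloxyphenyl)prop-2-enoyl chloride | O=C(Cl)/C=C/c1ccc(OCc2ccccc2)cc1
F5 | step 3 | dimethyl 2-[(E)-3-(4-benzyloxyphenyl)prop-2-enoyl]-3-oxopentanedioate (present as an enol, no defined configuration at C2) | COC(=O)CC(=O)C(C(=O)/C=C/c1ccc(OCc2ccccc2)cc1)C(=O)OC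
F6 | step 3 | racemic methyl 6-(4-benzyloxyphenyl)-2-(2-methoxy-2-oxoethyl)-4-oxo-5,6-dihydro-4H-pyran-3-carboxylate | COC(=O)CC1=C(C(=O)OC)C(=O)CC(c2ccc(OCc3ccccc3)cc2)O1
F7 | step 7 | apigenin | O=c1cc(-c2ccc(O)cc2)oc2cc(O)cc(O)c12
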